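**Retrosynthetic overview**
- With tetralone numbering (C1 ketone, C3 carbinol, C4a/C8a ring fusion, C5 pyranone, C6 isopentyl, C8 phenol; ring A benzene, ring B cyclohexanone), the C1 ketone and the C3 carbinol form a β-hydroxy ketone. Bond C2–C3 is cut, so that ring B closes last and C3, the only stereocentre, is set in that closure (after it only the two methoxymethyl ethers are removed).
- The keto aldehyde precursor (acetyl on C8a, 2-oxoethyl on C4a) comes from a cyclic mixed methyl ketal, a 1-methoxy-1-methylisochromane that masks both groups while the pyranone is built on C5.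
- The pyranone ring comes from a C5 aldehyde and the dianion of methyl acetoacetate (aldol addition, oxidation, lactonisation). The aldehyde comes from the C5 bromide, and the ketal from a dihydroisocoumarin and MeLi.
- The dihydroisocoumarin comes from a toluate by lateral hydroxymethylation. The toluate comes from methyl orsellinate by 4-triflation, isopentyl Kumada coupling and para-bromination.
- Ring order: ring A is bought, then the temporary isochromane ring, then the pyranone ring, then ring B.

Key step: step 13

Remarks on the chemistry: Atom numbers in the text are those of the tetralone skeleton given above. The (R,R) enantiomer of the ProPhenol ligand is assumed to give (3R), by transposing the facial preference of the intermolecular reaction to this substrate; the (S,S) ligand would be used if the sense proved opposite. The ketal carbon in compounds 10–17 is racemic and is destroyed in step 11. The aryl–pyranone bond is assumed to rotate freely.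

Step 1
Reactants: 1 methyl orsellinate (methyl 2,4-dihydroxy-6-methylbenzoate)
Product: 2 methyl 2-hydroxy-6-methyl-4-[(trifluoromethanesulfonyl)oxy]benzoate
Conditions: PhNTf2 (1.05 equiv), Et3N, CH2Cl2, 0 °C → rt
Reagents that add atoms: N-phenylbis(trifluoromethanesulfonimide), O=S(=O)(N(c1ccccc1)S(=O)(=O)C(F)(F)F)C(F)(F)F
Why: Selective O-sulfonylation (triflation) should take place at the free and more acidic 4-hydroxyl, because the 2-hydroxyl is held in a hydrogen bond to the ester carbonyl and is shielded by it.

Step 2
Reactants: 2 methyl 2-hydroxy-6-methyl-4-[(trifluoromethanesulfonyl)oxy]benzoate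
Product: 3 methyl 2-(methoxymethoxy)-6-methyl-4-[(trifluoromethanesulfonyl)oxy]benzoate
Conditions: MOMCl, i-Pr2NEt, CH2Cl2, 0 → 40 °C
Reagents that add atoms: chloromethyl methyl ether, COCCl
Why: O-alkylation of the remaining phenol with the reactive chloromethyl ether (MOM protection) removes the acidic proton before the Grignard coupling and is compatible with the aryl triflate.

Step 3
Reactants: 3 methyl 2-(methoxymethoxy)-6-methyl-4-[(trifluoromethanesulfonyl)oxy]benzoate; 4 isopentylmagnesium bromide (3-methylbutylmagnesium bromide)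
Product: 5 methyl 2-(methoxymethoxy)-6-methyl-4-(3-methylbutyl)benzoate
Conditions: 4 (1.3 equiv), Fe(acac)3 (5 mol%), THF/NMP, 0 °C
Reagents that add atoms: isopentylmagnesium bromide, CC(C)CC[Mg]Br
Why: Iron-catalysed Kumada-type cross-coupling of an aryl triflate activated by its para ester with a primary alkyl Grignard reagent is fast at 0 °C, so the doubly ortho-substituted ester should not be attacked.

Step 4
Reactants: 5 methyl 2-(methoxymethoxy)-6-methyl-4-(3-methylbutyl)benzoate
Product: 6 methyl 3-bromo-6-(methoxymethoxy)-2-methyl-4-(3-methylbutyl)benzoate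
Conditions: NBS (1.05 equiv), MeCN, 0 °C → rt, dark
Reagents that add atoms: N-bromosuccinimide, O=C1CCC(=O)N1Br
Why: Electrophilic aromatic bromination with NBS in MeCN is para-selective for alkoxyarenes even when the para position lies between two alkyl groups (as in 3,5-dialkylanisoles), and the ortho position is further shielded by the methoxymethoxy group, so bromine should enter at the carbon that becomes C5.

Step 5
Reactants: 6 methyl 3-bromo-6-(methoxymethoxy)-2-methyl-4-(3-methylbutyl)benzoate; 7 formaldehyde (monomer, from cracked paraformaldehyde)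
Product: 9 5-bromo-8-(methoxymethoxy)-6-(3-methylbutyl)-3,4-dihydro-1H-isochromen-1-one, via hydroxy ester 8 (not isolated)
Conditions: LiN(i-Pr)2 (1.2 equiv), THF, −78 °C; CH2O (g, from cracked paraformaldehyde), −78 → 0 °C; NH4Cl (aq)
Reagents that add atoms: formaldehyde, C=O
Why: Lateral lithiation of the ortho-toluate methyl group gives an ester-stabilised benzylic anion that adds to formaldehyde (hydroxymethylation), and the primary alkoxide lactonises onto the neighbouring ester, while the aryl bromide, which has no ortho hydrogen, is inert to the amide base.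

Step 6
Reactants: 9 5-bromo-8-(methoxymethoxy)-6-(3-methylbutyl)-3,4-dihydro-1H-isochromen-1-one
Product: 11 5-bromo-1-methoxy-8-(methoxymethoxy)-1-methyl-6-(3-methylbutyl)-3,4-dihydro-1H-isochromene (racemic), via lactol 10 (not isolated)
Conditions: MeLi (1.1 equiv), THF, −78 °C; NH4Cl (aq); then MeOH, PPTS (cat.), 3 Å MS, rt
Reagents that add atoms: methyllithium, [Li]C; methanol, CO
Why: Mono-addition of MeLi to a lactone stops at the lithium hemiketal at −78 °C, and acid-catalysed ketalisation of the resulting lactol in MeOH gives the cyclic mixed methyl ketal, which masks the future acetyl group and primary alcohol in one ring that is inert to the organolithium and enolate steps that follow.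

Step 7
Reactants: 11 5-bromo-1-methoxy-8-(methoxymethoxy)-1-methyl-6-(3-methylbutyl)-3,4-dihydro-1H-isochromene
Product: 12 1-methoxy-8-(methoxymethoxy)-1-methyl-6-(3-methylbutyl)-3,4-dihydro-1H-isochromene-5-carbaldehyde (racemic)
Conditions: t-BuLi (2.1 equiv), THF, −78 °C; DMF, −78 → 0 °C; NH4Cl (aq)
Reagents that add atoms: N,N-dimethylformamide, CN(C)C=O
Why: Bromine–lithium exchange with two equivalents of t-BuLi is faster at −78 °C than any deprotonation, and the hindered aryllithium is formylated by DMF (Bouveault-type formylation).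

Step 8
Reactants: 12 1-methoxy-8-(methoxymethoxy)-1-methyl-6-(3-methylbutyl)-3,4-dihydro-1H-isochromene-5-carbaldehyde; 13 methyl acetoacetate
Product: 14 methyl 5-hydroxy-5-[1-methoxy-8-(methoxymethoxy)-1-methyl-6-(3-methylbutyl)-3,4-dihydro-1H-isochromen-5-yl]-3-oxopentanoate (mixture of diastereomers)
Conditions: 13, LiN(i-Pr)2 (2.1 equiv), THF, 0 °C; then 12, −78 → −20 °C; NH4Cl (aq)
Reagents that add atoms: methyl acetoacetate, COC(=O)CC(C)=O
Why: The dianion of methyl acetoacetate reacts with aldehydes at its terminal γ-carbon (Huckin–Weiler aldol addition), which attaches the whole carbon chain of the pyranone to the hindered aldehyde.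

Step 9
Reactants: 14 methyl 5-hydroxy-5-[1-methoxy-8-(methoxymethoxy)-1-methyl-6-(3-methylbutyl)-3,4-dihydro-1H-isochromen-5-yl]-3-oxopentanoate
Product: 15 methyl 5-[1-methoxy-8-(methoxymethoxy)-1-methyl-6-(3-methylbutyl)-3,4-dihydro-1H-isochromen-5-yl]-3,5-dioxopentanoate
Conditions: DMP, pyridine, CH2Cl2, 0 °C → rt
Reagents that add atoms: none
Why: Dess–Martin oxidation of the benzylic secondary alcohol under pyridine buffering should give the 3,5-dioxo ester without exposing the ketal to acid.

Step 10
Reactants: 15 methyl 5-[1-methoxy-8-(methoxymethoxy)-1-methyl-6-(3-methylbutyl)-3,4-dihydro-1H-isochromen-5-yl]-3,5-dioxopentanoate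
Product: 17 6-[1-methoxy-8-(methoxymethoxy)-1-methyl-6-(3-methylbutyl)-3,4-dihydro-1H-isochromen-5-yl]-4-(methoxymethoxy)-2H-pyran-2-one, via hydroxypyranone 16 (not isolated)
Conditions: DBU (1.2 equiv), PhMe, 60 °C; then MOMCl (2 equiv), CH2Cl2, 0 °C
Reagents that add atoms: chloromethyl methyl ether, COCCl
Why: Base-promoted lactonisation of a 3,5-dioxo ester through its enol oxygen is the standard route to 6-aryl-4-hydroxy-2-pyranones, and O-alkylation of the resulting pyranonate at its 4-oxygen with MOMCl in the same flask avoids an acidic work-up that would endanger the ketal.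

Step 11
Reactants: 17 6-[1-methoxy-8-(methoxymethoxy)-1-methyl-6-(3-methylbutyl)-3,4-dihydro-1H-isochromen-5-yl]-4-(methoxymethoxy)-2H-pyran-2-one
Product: 18 6-[3-acetyl-2-(2-hydroxyethyl)-4-(methoxymethoxy)-6-(3-methylbutyl)phenyl]-4-(methoxymethoxy)-2H-pyran-2-one (in equilibrium with its cyclic hemiketal)
Conditions: PPTS (cat.), acetone/H2O (10:1), rt
Reagents that add atoms: water, O
Why: Acid-catalysed hydrolysis of a mixed ketal of an aryl ketone runs through a tertiary benzylic oxocarbenium ion and is far faster than cleavage of the methoxymethyl ethers, so the acetyl group and the primary alcohol should be released selectively.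

Step 12
Reactants: 18 6-[3-acetyl-2-(2-hydroxyethyl)-4-(methoxymethoxy)-6-(3-methylbutyl)phenyl]-4-(methoxymethoxy)-2H-pyran-2-one
Product: 19 2-[2-acetyl-3-(methoxymethoxy)-6-[4-(methoxymethoxy)-2-oxo-2H-pyran-6-yl]-5-(3-methylbutyl)phenyl]acetaldehyde
Conditions: DMP, pyridine, CH2Cl2, 0 °C; short work-up, used crude
Reagents that add atoms: none
Why: Dess–Martin oxidation of the primary alcohol, whose open hydroxy ketone form is drained from the hemiketal equilibrium, should give the arylacetaldehyde under buffered, nearly neutral conditions that avoid premature aldol closure.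

Step 13
Reactants: 19 2-[2-acetyl-3-(methoxymethoxy)-6-[4-(methoxymethoxy)-2-oxo-2H-pyran-6-yl]-5-(3-methylbutyl)phenyl]acetaldehyde
Product: 20 (3R)-3-hydroxy-8-(methoxymethoxy)-5-[4-(methoxymethoxy)-2-oxo-2H-pyran-6-yl]-6-(3-methylbutyl)-3,4-dihydronaphthalen-1(2H)-one
Conditions: (R,R)-ProPhenol (2,6-bis{[(2R)-2-(hydroxydiphenylmethyl)pyrrolidin-1-yl]methyl}-4-methylphenol, 10 mol%), Et2Zn (20 mol%), Ph3P=S (15 mol%), 4 Å MS, THF (0.02 M), −20 °C
Reagents that add atoms: none
Why: Proposed new method: the zinc alkoxide of the dinuclear complex formed from Et2Zn and the ligand deprotonates the C8a acetyl methyl group to a zinc enolate while the second zinc binds the aldehyde oxygen, C2 adds to the aldehyde carbon to form bond C2–C3, and proton transfer from the next substrate molecule releases the zinc aldolate. The closest known reaction type is the intermolecular direct asymmetric aldol of aryl methyl ketones with aldehydes under the same dinuclear zinc catalysis, which has not been shown for an intramolecular closure or for an arylacetaldehyde acceptor. Ring B closes in a 6-(enolexo)-exo-trig mode. The C3 stereocentre is controlled by the chiral bimetallic pocket, which should expose one enantiotopic face of the bound aldehyde to the enolate held on the neighbouring zinc, the ortho relationship of donor and acceptor on ring A leaving one chair-like arrangement. The step needs enantiofacial selectivity and donor–acceptor chemoselectivity; the latter is secured in the substrate because the more acidic aldehyde α-position could only close a four-membered ring, so its reversible enolisation is unproductive, while dilution and low temperature should hold back intermolecular condensation and dehydration to the naphthol.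

Step 14
Reactants: 20 (3R)-3-hydroxy-8-(methoxymethoxy)-5-[4-(methoxymethoxy)-2-oxo-2H-pyran-6-yl]-6-(3-methylbutyl)-3,4-dihydronaphthalen-1(2H)-one
Product: 21 (3R)-3,8-dihydroxy-5-(4-hydroxy-2-oxo-2H-pyran-6-yl)-6-(3-methylbutyl)-3,4-dihydronaphthalen-1(2H)-one (target)
Conditions: MgBr2·OEt2, n-BuSH, Et2O, 0 °C → rt
Reagents that add atoms: none
Why: Lewis acid-assisted acetal cleavage, in which MgBr2 activates each methoxymethyl ether and the thiol takes up the methoxymethyl group, should free both hydroxyls under conditions mild enough not to dehydrate the β-hydroxy ketone, so that the C3 configuration is kept.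

**Compound list**
1 | methyl orsellinate (methyl 2,4-dihydroxy-6-methylbenzoate) | COC(=O)c1c(C)cc(O)cc1O | starting material
2 | methyl 2-hydroxy-6-methyl-4-[(trifluoromethanesulfonyl)oxy]benzoate | COC(=O)c1c(C)cc(OS(=O)(=O)C(F)(F)F)cc1O | intermediate
3 | methyl 2-(methoxymethoxy)-6-methyl-4-[(trifluoromethanesulfonyl)oxy]benzoate | COCOc1cc(OS(=O)(=O)C(F)(F)F)cc(C)c1C(=O)OC | intermediate
4 | isopentylmagnesium bromide | CC(C)CC[Mg]Br | starting material
5 | methyl 2-(methoxymethoxy)-6-methyl-4-(3-methylbutyl)benzoate | COCOc1cc(CCC(C)C)cc(C)c1C(=O)OC | intermediate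
6 | methyl 3-bromo-6-(methoxymethoxy)-2-methyl-4-(3-methylbutyl)benzoate | COCOc1cc(CCC(C)C)c(Br)c(C)c1C(=O)OC | intermediate
7 | formaldehyde (monomer from paraformaldehyde) | C=O | starting material
8 | methyl 3-bromo-2-(2-hydroxyethyl)-6-(methoxymethoxy)-4-(3-methylbutyl)benzoate (hydroxy ester, not isolated) | COCOc1cc(CCC(C)C)c(Br)c(CCO)c1C(=O)OC | intermediate
9 | 5-bromo-8-(methoxymethoxy)-6-(3-methylbutyl)-3,4-dihydro-1H-isochromen-1-one | COCOc1cc(CCC(C)C)c(Br)c2c1C(=O)OCC2 | intermediate
10 | 5-bromo-8-(methoxymethoxy)-1-methyl-6-(3-methylbutyl)-3,4-dihydro-1H-isochromen-1-ol (racemic lactol, not isolated) | COCOc1cc(CCC(C)C)c(Br)c2c1C(C)(O)OCC2 | intermediate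
11 | 5-bromo-1-methoxy-8-(methoxymethoxy)-1-methyl-6-(3-methylbutyl)-3,4-dihydro-1H-isochromene (racemic) | COCOc1cc(CCC(C)C)c(Br)c2c1C(C)(OC)OCC2 | intermediate
12 | 1-methoxy-8-(methoxymethoxy)-1-methyl-6-(3-methylbutyl)-3,4-dihydro-1H-isochromene-5-carbaldehyde (racemic) | COCOc1cc(CCC(C)C)c(C=O)c2c1C(C)(OC)OCC2 | intermediate
13 | methyl acetoacetate | COC(=O)CC(C)=O | starting material
14 | methyl 5-hydroxy-5-[1-methoxy-8-(methoxymethoxy)-1-methyl-6-(3-methylbutyl)-3,4-dihydro-1H-isochromen-5-yl]-3-oxopentanoate (diastereomer mixture) | COCOc1cc(CCC(C)C)c(C(O)CC(=O)CC(=O)OC)c2c1C(C)(OC)OCC2 | intermediate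
15 | methyl 5-[1-methoxy-8-(methoxymethoxy)-1-methyl-6-(3-methylbutyl)-3,4-dihydro-1H-isochromen-5-yl]-3,5-dioxopentanoate (racemic) | COCOc1cc(CCC(C)C)c(C(=O)CC(=O)CC(=O)OC)c2c1C(C)(OC)OCC2 | intermediate
16 | 4-hydroxy-6-[1-methoxy-8-(methoxymethoxy)-1-methyl-6-(3-methylbutyl)-3,4-dihydro-1H-isochromen-5-yl]-2H-pyran-2-one (racemic, not isolated) | COCOc1cc(CCC(C)C)c(-c3cc(O)cc(=O)o3)c2c1C(C)(OC)OCC2 | intermediate
17 | 6-[1-methoxy-8-(methoxymethoxy)-1-methyl-6-(3-methylbutyl)-3,4-dihydro-1H-isochromen-5-yl]-4-(methoxymethoxy)-2H-pyran-2-one (racemic) | COCOc1cc(CCC(C)C)c(-c3cc(OCOC)cc(=O)o3)c2c1C(C)(OC)OCC2 | intermediate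
18 | 6-[3-acetyl-2-(2-hydroxyethyl)-4-(methoxymethoxy)-6-(3-methylbutyl)phenyl]-4-(methoxymethoxy)-2H-pyran-2-one | CC(=O)c1c(OCOC)cc(CCC(C)C)c(-c2cc(OCOC)cc(=O)o2)c1CCO | intermediate
19 | 2-[2-acetyl-3-(methoxymethoxy)-6-[4-(methoxymethoxy)-2-oxo-2H-pyran-6-yl]-5-(3-methylbutyl)phenyl]acetaldehyde | CC(C)CCc1cc(OCOC)c(C(C)=O)c(CC=O)c1-c1cc(OCOC)cc(=O)o1 | intermediate
20 | (3R)-3-hydroxy-8-(methoxymethoxy)-5-[4-(methoxymethoxy)-2-oxo-2H-pyran-6-yl]-6-(3-methylbutyl)-3,4-dihydronaphthalen-1(2H)-one | CC(C)CCc1cc(OCOC)c2c(c1-c1cc(OCOC)cc(=O)o1)C[C@@H](O)CC2=O | intermediate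
21 | (3R)-3,8-dihydroxy-5-(4-hydroxy-2-oxo-2H-pyran-6-yl)-6-(3-methylbutyl)-3,4-dihydronaphthalen-1(2H)-one | CC(C)CCc1cc(O)c2c(c1-c1cc(O)cc(=O)o1)C[C@@H](O)CC2=O | target

**Totals**
Total step count: 14. Longest linear sequence: 14 steps (1 to 21; the route is fully linear).

**Steps most likely to fail**

1. Step 13 (closure of ring B). The catalyst may be tied up by the unproductive zinc enolate of the arylacetaldehyde, the closure may run with poor facial selectivity, or the aldol may dehydrate and aromatise. The fallback sets out from 19 and comes back at 20. Keto aldehyde 19 is closed without chiral control by treating it at −78 °C in THF with slightly less than one equivalent of LiN(SiMe3)2 and quenching cold with AcOH; reversible proton transfer should funnel the material through the ketone enolate to the racemic bis(methoxymethyl) ether F1. F1 is then resolved by preparative chromatography on a chiral stationary phase (cellulose tris(3,5-dimethylphenylcarbamate)). The (3R) enantiomer is 20 and the (3S)-configured bis(methoxymethyl) ether F2 is set aside. The configuration is assigned by Mosher ester analysis before step 14.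

2. Step 5 (lateral hydroxymethylation). Formaldehyde gas may repolymerise before it is captured, or the benzylic anion may be quenched by proton return, so that conversion stalls. The fallback sets out from 6 and comes back at 9. The same benzylic anion (LiN(i-Pr)2, THF, −78 °C) is trapped with CO2, a far more efficient electrophile, to give the arylacetic acid half ester F3. BH3·SMe2 in THF then reduces the free acid in preference to the methyl ester to the hydroxy ester 8, which is closed to lactone 9 with catalytic NaH in THF.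

3. Step 6 (MeLi addition and ketal formation). A second MeLi may add after ring opening of the hemiketal, or the mixed ketal and the methoxymethyl ethers may not survive the acid used to form it, chromatography or the later hydrolysis in step 11. The fallback sets out from 9 and comes back at 18; it masks both functions at the alcohol oxidation level instead of as a ketal.
   - Lactone 9 is treated with MeLi as before and the crude lactol 10 is reduced with NaBH4 in MeOH to the racemic diol F4.
   - TBSOTf and 2,6-lutidine give the bis(silyl ether) F5.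
   - Bromine–lithium exchange with t-BuLi and formylation with DMF give the aldehyde F6.
   - Addition of the dianion of 13 gives the hydroxy keto ester F7, and Dess–Martin oxidation gives the dioxo ester F8.
   - DBU followed by MOMCl gives the protected pyranone F10 by way of the hydroxypyranone F9.
   - HF·pyridine in THF removes both silyl groups to give the diol F11.
   - MnO2 in CH2Cl2 oxidises only the benzylic secondary alcohol of F11 and gives 18. This order avoids the lactol-to-lactone over-oxidation that a simultaneous oxidation of both alcohols would risk. The route resumes at step 12.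

**Further compounds**
F1 | step 13 | racemic 3-hydroxy-8-(methoxymethoxy)-5-[4-(methoxymethoxy)-2-oxo-2H-pyran-6-yl]-6-(3-methylbutyl)-3,4-dihydronaphthalen-1(2H)-one | CC(C)CCc1cc(OCOC)c2c(c1-c1cc(OCOC)cc(=O)o1)CC(O)CC2=O
F2 | step 13 | (3S)-3-hydroxy-8-(methoxymethoxy)-5-[4-(methoxymethoxy)-2-oxo-2H-pyran-6-yl]-6-(3-methylbutyl)-3,4-dihydronaphthalen-1(2H)-one | CC(C)CCc1cc(OCOC)c2c(c1-c1cc(OCOC)cc(=O)o1)C[C@H](O)CC2=O
F3 | step 5 | 2-[2-bromo-6-(methoxycarbonyl)-5-(methoxymethoxy)-3-(3-methylbutyl)phenyl]acetic acid | COCOc1cc(CCC(C)C)c(Br)c(CC(=O)O)c1C(=O)OC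
F4 | step 6 | 1-[3-bromo-2-(2-hydroxyethyl)-6-(methoxymethoxy)-4-(3-methylbutyl)phenyl]ethan-1-ol (racemic) | COCOc1cc(CCC(C)C)c(Br)c(CCO)c1C(C)O
F5 | step 6 | bis(tert-butyldimethylsilyl) ether of F4 (racemic) | COCOc1cc(CCC(C)C)c(Br)c(CCO[Si](C)(C)C(C)(C)C)c1C(C)O[Si](C)(C)C(C)(C)C
F6 | step 6 | 3-[1-(tert-butyldimethylsilyloxy)ethyl]-2-[2-(tert-butyldimethylsilyloxy)ethyl]-4-(methoxymethoxy)-6-(3-methylbutyl)benzaldehyde (racemic) | COCOc1cc(CCC(C)C)c(C=O)c(CCO[Si](C)(C)C(C)(C)C)c1C(C)O[Si](C)(C)C(C)(C)C
F7 | step 6 | methyl 5-hydroxy-3-oxo-5-aryl-pentanoate from F6 (aryl as in F6; diastereomer mixture) | COCOc1cc(CCC(C)C)c(C(O)CC(=O)CC(=O)OC)c(CCO[Si](C)(C)C(C)(C)C)c1C(C)O[Si](C)(C)C(C)(C)C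
F8 | step 6 | methyl 3,5-dioxo-5-aryl-pentanoate from F7 (racemic) | COCOc1cc(CCC(C)C)c(C(=O)CC(=O)CC(=O)OC)c(CCO[Si](C)(C)C(C)(C)C)c1C(C)O[Si](C)(C)C(C)(C)C
F9 | step 6 | 6-aryl-4-hydroxy-2H-pyran-2-one from F8 (bis-silyl ether, racemic) | COCOc1cc(CCC(C)C)c(-c2cc(O)cc(=O)o2)c(CCO[Si](C)(C)C(C)(C)C)c1C(C)O[Si](C)(C)C(C)(C)C
F10 | step 6 | 6-aryl-4-(methoxymethoxy)-2H-pyran-2-one from F9 (bis-silyl ether, racemic) | COCOc1cc(CCC(C)C)c(-c2cc(OCOC)cc(=O)o2)c(CCO[Si](C)(C)C(C)(C)C)c1C(C)O[Si](C)(C)C(C)(C)C
F11 | step 6 | 6-[3-(1-hydroxyethyl)-2-(2-hydroxyethyl)-4-(methoxymethoxy)-6-(3-methylbutyl)phenyl]-4-(methoxymethoxy)-2H-pyran-2-one (racemic) | COCOc1cc(CCC(C)C)c(-c2cc(OCOC)cc(=O)o2)c(CCO)c1C(C)O
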